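Assumption: the SMILES is read as (3R,7R) in azaphilone numbering (O2; C3 = CH(CH3)–O; C4a/C8a = ring fusion; C7 = quaternary carbon). This numbering is used throughout.

## Retrosynthetic overview

1. The C7–O(stearoyl) bond is made last, by dearomatising acyloxylation (Wessely type) of a citrinin-like quinone methide with lead(IV) stearate, so no separate esterification is needed.
2. The dihydropyran is the dehydrated ring form of a 6-(2-hydroxypropyl)salicylaldehyde, which comes from half-reduction of a dihydroisocoumarin.
3. The carbocycle is the key ring. It forms by [4+2] cycloaddition of a 1,3-bis(silyloxy)diene with a chiral ynoate, followed by aromatisation and lactonisation.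
4. C3 is bought in (R)-propylene oxide, opened by lithiated ethyl propiolate. C7 is created on the C3-bearing bicycle, so its two epimers are diastereomers.
5. Ring order: benzene ring (Diels–Alder), then δ-lactone, then dihydropyran with the dearomatised dione.

## Route

Step 1
Reactants: 1 (R)-propylene oxide [(2R)-2-methyloxirane]; 2 ethyl propiolate
Product: 3 ethyl (5R)-5-hydroxyhex-2-ynoate
Conditions: 2, n-BuLi, THF, −78 °C; BF3·OEt2; then 1, −78 °C, 2 h; aq. NH4Cl
Reagents that add atoms: none
Why: In this Yamaguchi–Hirao alkynylation the BF3-activated epoxide is opened by SN2 attack at the unsubstituted CH2, so the bought C–O stereocentre is untouched and becomes C3 (R).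

Step 2
Reactants: 4 methyl 2-methyl-3-oxobutanoate
Product: 5 1-methoxy-2-methyl-1,3-bis(trimethylsilyloxy)buta-1,3-diene (E/Z mixture)
Conditions: TMSOTf (2.2 equiv), Et3N (2.5 equiv), Et2O, 0 °C → rt; pentane extraction
Reagents that add atoms: trimethylsilyl trifluoromethanesulfonate (TMSOTf), C[Si](C)(C)OS(=O)(=O)C(F)(F)F
Why: Double soft enolisation and O-silylation of the β-keto ester gives the Chan-type electron-rich diene, and no stereocentre is involved.

Step 3
Reactants: 3 ethyl (5R)-5-hydroxyhex-2-ynoate; 5 1-methoxy-2-methyl-1,3-bis(trimethylsilyloxy)buta-1,3-diene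
Product: 8 (3R)-6,8-dihydroxy-3,7-dimethyl-3,4-dihydro-1H-isochromen-1-one, via Diels–Alder adduct 6 (not isolated), via ethyl resorcylate 7 (not isolated)
Conditions: 5 (2.5 equiv, the excess covers O-silylation of the free OH), PhMe, 120 °C, sealed tube, 36 h; then TsOH·H2O, wet THF, rt → 60 °C
Reagents that add atoms: none
Why: In this normal-demand Diels–Alder reaction the nucleophilic CH2 terminus of 5 bonds to the β-carbon of the ynoate and the ketene-acetal carbon to the α-carbon; loss of MeOH aromatises 6, acid removes the silyl groups and closes the δ-lactone, and C3 is a spectator.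

Step 4
Reactants: 8 (3R)-6,8-dihydroxy-3,7-dimethyl-3,4-dihydro-1H-isochromen-1-one
Product: 10 2,4-dihydroxy-6-[(2R)-2-hydroxypropyl]-3-methylbenzaldehyde, via lactol 9 (not isolated)
Conditions: DIBAL-H (4 equiv), CH2Cl2, −78 °C, 2 h; MeOH, then aq. Rochelle salt
Reagents that add atoms: none
Why: In this partial lactone reduction two equivalents are spent on the phenols and the O8-aluminium-chelated tetrahedral intermediate survives at −78 °C; on work-up lactol 9 opens to the hydrogen-bonded salicylaldehyde, and C3 is untouched.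

Step 5
Reactants: 10 2,4-dihydroxy-6-[(2R)-2-hydroxypropyl]-3-methylbenzaldehyde; 11 stearic acid (octadecanoic acid)
Product: 13 (3R,7R)-3,7-dimethyl-6,8-dioxo-4,6,7,8-tetrahydro-3H-isochromen-7-yl octadecanoate (target), via quinone methide 12 (not isolated)
Conditions: Pb(OAc)4 (1.1 equiv) + 11 (4.5 equiv), PhMe, 40 °C, 15 mbar (AcOH stripped off); separately 10, TsOH (5 mol %), 4 Å MS, CH2Cl2, rt; combine at 0 °C in the dark; SiO2 chromatography
Reagents that add atoms: none
Why: In this Wessely-type dearomatising acyloxylation acid dehydrates 10 to the vinylogous acid 12, whose enol binds Pb(IV) and receives a stearate ligand at the methyl-bearing C7; the only stereochemical information present is the bought C3 centre, which is too remote from the flat C6–C7–C8 unit to give more than a weak facial bias, so 13 forms together with its 7S epimer and is isolated as the single (3R,7R) diastereomer by chromatography.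

## Compound list

1 | (R)-propylene oxide | C[C@@H]1CO1 | starting material
2 | ethyl propiolate | C#CC(=O)OCC | starting material
3 | ethyl (5R)-5-hydroxyhex-2-ynoate | CCOC(=O)C#CC[C@@H](C)O | intermediate
4 | methyl 2-methyl-3-oxobutanoate | COC(=O)C(C)C(C)=O | starting material
5 | 1-methoxy-2-methyl-1,3-bis(trimethylsilyloxy)buta-1,3-diene | C=C(O[Si](C)(C)C)C(C)=C(OC)O[Si](C)(C)C | intermediate
6 | ethyl 2-[(2R)-2-hydroxypropyl]-6-methoxy-5-methyl-4,6-bis(trimethylsilyloxy)cyclohexa-1,4-diene-1-carboxylate (Diels–Alder adduct) | CCOC(=O)C1=C(C[C@@H](C)O)CC(O[Si](C)(C)C)=C(C)C1(OC)O[Si](C)(C)C | intermediate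
7 | ethyl 2,4-dihydroxy-6-[(2R)-2-hydroxypropyl]-3-methylbenzoate | CCOC(=O)c1c(C[C@@H](C)O)cc(O)c(C)c1O | intermediate
8 | (3R)-6,8-dihydroxy-3,7-dimethyl-3,4-dihydro-1H-isochromen-1-one | C[C@@H]1Cc2cc(O)c(C)c(O)c2C(=O)O1 | intermediate
9 | (3R)-3,7-dimethyl-3,4-dihydro-1H-isochromene-1,6,8-triol (lactol, C1 epimers) | C[C@@H]1Cc2cc(O)c(C)c(O)c2C(O)O1 | intermediate
10 | 2,4-dihydroxy-6-[(2R)-2-hydroxypropyl]-3-methylbenzaldehyde | C[C@@H](O)Cc1cc(O)c(C)c(O)c1C=O | intermediate
11 | stearic acid | CCCCCCCCCCCCCCCCCC(=O)O | starting material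
12 | (3R)-8-hydroxy-3,7-dimethyl-4,6-dihydro-3H-isochromen-6-one (quinone methide) | C[C@@H]1CC2=CC(=O)C(C)=C(O)C2=CO1 | intermediate
13 | (3R,7R)-3,7-dimethyl-6,8-dioxo-4,6,7,8-tetrahydro-3H-isochromen-7-yl octadecanoate | CCCCCCCCCCCCCCCCCC(=O)O[C@]1(C)C(=O)C=C2C[C@@H](C)OC=C2C1=O | target

## Step count and risks

Total step count: 5. Longest linear sequence: 4 (steps 1, 3, 4, 5).

**Step 5 (most likely to fail).**
- There is no useful facial bias at C7, so at best about half of the material is the right epimer.
- The two C18 esters may be hard to separate.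
- Residual acetate on lead can scramble the ligand that is transferred.
- Fallback: separate C–O bond formation from acylation. It sets out from 10, which is dehydrated to 12 as before. Hydroxylative dearomatisation with IBX (cat. TFA, cat. n-Bu4NI, ClCH2CH2Cl, rt) transfers oxygen from I(V) to C7. This gives the tertiary alcohol (3R,7R)-7-hydroxy-3,7-dimethyl-3,4-dihydro-6H-isochromene-6,8(7H)-dione F1 and the (3R,7S)-7-hydroxy epimer F2. These compact, polar α-ketols are much easier to separate by chromatography or crystallisation than the fatty esters. F1 is acylated with stearoyl chloride (from 11 and SOCl2) with pyridine and DMAP in CH2Cl2, and the fallback comes back to the route at 13. F2 is not discarded: Zn in AcOH removes the α-ketol oxygen and returns it to 12 for another pass.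

**Step 4.**
- The bis(aluminium phenoxide) of 8 is an electron-rich, chelated lactone. It may be sluggish at −78 °C and over-reduce to the benzylic alcohol when warmed.
- Fallback: bring C1 in at the aldehyde oxidation level so that no redox adjustment is needed. It sets out from 1. Lithiated 3,3-diethoxyprop-1-yne (n-BuLi, BF3·OEt2, THF, −78 °C) opens the epoxide to (2R)-6,6-diethoxyhex-4-yn-2-ol F3. Formic acid in CH2Cl2 unmasks (5R)-5-hydroxyhex-2-ynal F4. This more reactive dienophile undergoes the same Diels–Alder/aromatisation with 5 (PhMe, 60–80 °C; then dilute HCl in THF), and the fallback comes back to the route at 10.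

**Step 3.**
- A β-alkyl ynoate is a slow dienophile, and 5 can decompose or merely transfer silicon at 120 °C.
- Fallback: build the arene without a cycloaddition. It sets out from 1. The starting arene 5-bromo-1,3-dimethoxy-2-methylbenzene F5 is lithiated (n-BuLi, THF, −78 °C), and the aryllithium opens 1 (BF3·OEt2) to (2R)-1-(3,5-dimethoxy-4-methylphenyl)propan-2-ol F6. An oxa-Pictet–Spengler reaction with HC(OMe)3 and cat. TsOH closes the ring at either of the two equivalent activated ortho positions. This gives (3R)-1,6,8-trimethoxy-3,7-dimethyl-3,4-dihydro-1H-isochromene F7. BBr3 (CH2Cl2, −78 → 0 °C), then water, removes the methyl groups, and the fallback comes back to the route at 10.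

## Further compounds

F1 | step 5 | (3R,7R)-7-hydroxy-3,7-dimethyl-3,4-dihydro-6H-isochromene-6,8(7H)-dione | O[C@]1(C)C(=O)C=C2C[C@@H](C)OC=C2C1=O
F2 | step 5 | (3R,7S)-7-hydroxy-3,7-dimethyl-3,4-dihydro-6H-isochromene-6,8(7H)-dione | O[C@@]1(C)C(=O)C=C2C[C@@H](C)OC=C2C1=O
F3 | step 4 | (2R)-6,6-diethoxyhex-4-yn-2-ol | CCOC(OCC)C#CC[C@@H](C)O
F4 | step 4 | (5R)-5-hydroxyhex-2-ynal | O=CC#CC[C@@H](C)O
F5 | step 3 | 5-bromo-1,3-dimethoxy-2-methylbenzene | COc1cc(Br)cc(OC)c1C
F6 | step 3 | (2R)-1-(3,5-dimethoxy-4-methylphenyl)propan-2-ol | COc1cc(C[C@@H](C)O)cc(OC)c1C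
F7 | step 3 | (3R)-1,6,8-trimethoxy-3,7-dimethyl-3,4-dihydro-1H-isochromene | C[C@@H]1Cc2cc(OC)c(C)c(OC)c2C(OC)O1
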